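**Strategy.** The target is epicatechin-(4β→8)-epicatechin 3-O-gallate-(4β→8)-epicatechin 3-O-gallate. Everything rests on the C4 methine of the middle unit: it lies between two phloroglucinol-type rings (C4a of its own ring A, C8 of the lower unit) and is therefore an acetal carbon in disguise. In one operation a Lewis acid turns an acyclic (2S,3R)-2-galloyloxy-3-aryloxy-3-arylpropanal diethyl acetal into the central pyran ring (bond C4–C4a) and then joins C4 to C8 of benzylated epicatechin gallate, setting C4 trans to the gallate. The precursor is an aryl ether with no heterocycle; the outer flavan units come intact from (−)-epicatechin and the top unit is attached last.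

Key step: step 8

Remark: compounds 3, 6, 7, 10 and the L-fructose-derived Shi ketone are taken as commercially available.

**Step 1**
Reactants: 1 (−)-epicatechin
Product: 2 5,7,3',4'-tetra-O-benzyl-(−)-epicatechin
Conditions: BnBr (4.4 equiv), K2CO3, DMF, 0 °C to rt
Reagents that add atoms: benzyl bromide, BrCc1ccccc1
Why: Williamson etherification; K2CO3 deprotonates only the four phenols, so the secondary 3-OH stays free and C2 and C3 are untouched.

**Step 2**
Reactants: 2 tetra-O-benzylepicatechin; 3 3,4,5-tris(benzyloxy)benzoic acid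
Product: 4 5,7,3',4'-tetra-O-benzyl-(−)-epicatechin 3-O-[3,4,5-tris(benzyloxy)benzoate] (bottom-unit nucleophile)
Conditions: DCC, DMAP (cat.), CH2Cl2, rt
Reagents that add atoms: none
Why: Steglich esterification of the secondary alcohol through the N-acylpyridinium ion; the C3–O bond is not broken, so configuration is retained.

**Step 3**
Reactants: 2 tetra-O-benzylepicatechin
Product: 5 5,7,3',4'-tetra-O-benzyl-4β-(2-ethoxyethoxy)-(−)-epicatechin (top-unit electrophile, free 3-OH)
Conditions: DDQ (2 equiv), 2-ethoxyethanol, CH2Cl2, rt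
Reagents that add atoms: 2-ethoxyethanol, CCOCCO
Why: DDQ benzylic oxidation; hydride abstraction at C4 gives the ring A-stabilized cation, which the alcohol traps trans to the axial 3-OH (4β).

**Step 4**
Reactants: 6 4-bromo-1,2-bis(benzyloxy)benzene; 7 (E)-2-(3,3-diethoxyprop-1-en-1-yl)-4,4,5,5-tetramethyl-1,3,2-dioxaborolane
Product: 8 (E)-1,2-bis(benzyloxy)-4-(3,3-diethoxyprop-1-en-1-yl)benzene
Conditions: PdCl2(dppf) (3 mol %), K2CO3, 1,4-dioxane/H2O, 80 °C
Reagents that add atoms: none
Why: Suzuki–Miyaura coupling with retention of the E geometry of the alkenylboronate; the acetal is stable to the basic medium.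

**Step 5**
Reactants: 8 (E)-alkene acetal
Product: 9 (2R,3S)-3-[3,4-bis(benzyloxy)phenyl]-2-(diethoxymethyl)oxirane (trans)
Conditions: 1,2:4,5-di-O-isopropylidene-β-L-erythro-2,3-hexodiulo-2,6-pyranose (L-fructose-derived Shi ketone, 30 mol %), Oxone (2KHSO5·KHSO4·K2SO4), K2CO3, Bu4NHSO4 (cat.), MeCN/CH2(OMe)2/aq. Na2B4O7 buffer (pH 10.5), 0 °C
Reagents that add atoms: potassium peroxymonosulfate (from Oxone), [K+].[O-]S(=O)(=O)OO
Why: Shi asymmetric epoxidation; the chiral dioxirane transfers oxygen stereospecifically to the E-alkene through a spiro transition state, and the L-series ketone selects the face opposite to that attacked by the D-fructose ketone (which gives R,R-epoxides from trans-β-substituted styrenes), so the (2R,3S)-epoxide should result.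

**Step 6**
Reactants: 9 trans-epoxy acetal; 10 3,5-bis(benzyloxy)phenol
Product: 11 (2R,3R)-3-[3,4-bis(benzyloxy)phenyl]-3-[3,5-bis(benzyloxy)phenoxy]-1,1-diethoxypropan-2-ol (anti)
Conditions: 10 (1.5 equiv), Cs2CO3 (0.3 equiv), DMF, 70 °C
Reagents that add atoms: none
Why: base-mediated SN2 opening of the epoxide by the phenoxide at the benzylic carbon (the other carbon is shielded and deactivated by the acetal) with inversion, giving the anti hydroxy ether; the basic medium avoids ionization of the electron-rich benzylic epoxide.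

**Step 7**
Reactants: 11 anti hydroxy ether; 3 3,4,5-tris(benzyloxy)benzoic acid
Product: 12 (2S,3R)-3-[3,4-bis(benzyloxy)phenyl]-3-[3,5-bis(benzyloxy)phenoxy]-1,1-diethoxypropan-2-yl 3,4,5-tris(benzyloxy)benzoate (syn)
Conditions: PPh3, DIAD, toluene, 0 °C to rt
Reagents that add atoms: none
Why: Mitsunobu esterification; the gallate carboxylate displaces the alkoxyphosphonium group with inversion at C2, turning the anti into the syn arrangement that maps onto the 2,3-cis flavan and installing the middle gallate at the same time.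

**Step 8**
Reactants: 12 syn acetal gallate; 4 bottom-unit nucleophile
Product: 14 perbenzylated epicatechin 3-O-gallate-(4β→8)-epicatechin 3-O-gallate (protected middle–bottom dimer), via 4-ethoxyflavan gallate 13 (not isolated)
Conditions: 4 (3 equiv), TMSOTf (0.3 equiv), 4 Å MS, CH2Cl2, −78 to −30 °C, slow addition of 12; Et3N quench
Reagents that add atoms: none
Why: TMSOTf ionizes the diethyl acetal of 12 to an oxocarbenium ion (buffered as a dioxolenium ion by the neighbouring galloyl carbonyl), the tethered 3,5-bis(benzyloxy)phenoxy ring attacks it to give the 4-ethoxyflavan 13, and a second ionization gives the 2,4,6-trioxygenated benzylic C4 cation, which C8 of 4 captures. The closest known reaction types are the acetal-initiated Friedel–Crafts cyclization of 3-aryloxypropanal acetals to 4-alkoxychromans and the Lewis acid-mediated coupling of 4-alkoxyflavan-3-ol electrophiles with flavan-3-ol nucleophiles, here run in one flask. The pyran ring (O1, C2, C3, C4, C4a, C8a) closes by formation of the C4–C4a bond in a 6-exo-trig attack of the arene on the oxocarbenium carbon. The only new stereocenter, C4, is set in the second event by substrate control: the nucleophile enters anti to the pseudoaxial 3-O-galloyl group (which can bridge C4 as a dioxolenium ion) and to the C2 aryl group, giving the 3,4-trans (4β) product, while C2 and C3 are carried unchanged from 12. The step needs ring closure before intermolecular capture (secured by the six-membered intramolecular pathway and slow addition of 12), no regiochoice in the cyclization (the two ortho positions are equivalent and the para position cannot reach), attack at C8 and not C6 of 4 (the known preference of benzylated flavan-3-ol nucleophiles) and suppression of self-condensation through the free C6 and C8 of the new ring A (excess of 4).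

**Step 9**
Reactants: 14 protected middle–bottom dimer; 5 top-unit electrophile
Product: 15 octadeca-O-benzyl epicatechin-(4β→8)-epicatechin 3-O-gallate-(4β→8)-epicatechin 3-O-gallate (protected trimer)
Conditions: 14 (1.5 equiv), TMSOTf (cat.), CH2Cl2, −78 to −40 °C; Et3N quench
Reagents that add atoms: none
Why: Lewis acid-promoted interflavan coupling (Friedel–Crafts alkylation); loss of the 4-(2-ethoxyethoxy) group gives the C4 cation of the top unit, which should be attacked trans to its axial 3-OH by C8 of the middle unit, the most nucleophilic free position of 14 (flanked by O1 and the 7-benzyloxy group), as is usual for chain extension of a 4→8 dimer.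

**Step 10**
Reactants: 15 protected trimer
Product: 16 epicatechin-(4β→8)-epicatechin 3-O-gallate-(4β→8)-epicatechin 3-O-gallate (CNP0279403.1)
Conditions: H2 (1 atm), Pd(OH)2/C, THF/MeOH/H2O, rt
Reagents that add atoms: none
Why: hydrogenolysis of all eighteen benzyl ethers under neutral conditions; the gallate esters, both interflavan bonds and the cyclic O1–C2 ethers should survive, as is usual for benzylated procyanidin gallates.

**Compound list**

1 | (−)-epicatechin | O[C@@H]1Cc2c(O)cc(O)cc2O[C@@H]1c1ccc(O)c(O)c1 | starting material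
2 | 5,7,3',4'-tetra-O-benzyl-(−)-epicatechin (2R,3R) | O[C@@H]1Cc2c(OCc3ccccc3)cc(OCc3ccccc3)cc2O[C@@H]1c1ccc(OCc2ccccc2)c(OCc2ccccc2)c1 | intermediate
3 | 3,4,5-tris(benzyloxy)benzoic acid | OC(=O)c1cc(OCc2ccccc2)c(OCc2ccccc2)c(OCc2ccccc2)c1 | starting material
4 | 5,7,3',4'-tetra-O-benzyl-(−)-epicatechin 3-O-[3,4,5-tris(benzyloxy)benzoate] | O=C(O[C@@H]1Cc2c(OCc3ccccc3)cc(OCc3ccccc3)cc2O[C@@H]1c1ccc(OCc2ccccc2)c(OCc2ccccc2)c1)c1cc(OCc2ccccc2)c(OCc2ccccc2)c(OCc2ccccc2)c1 | intermediate
5 | 5,7,3',4'-tetra-O-benzyl-4β-(2-ethoxyethoxy)-(−)-epicatechin (2,3-cis, 3,4-trans) | CCOCCO[C@H]1c2c(OCc3ccccc3)cc(OCc3ccccc3)cc2O[C@H](c2ccc(OCc3ccccc3)c(OCc3ccccc3)c2)[C@@H]1O | intermediate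
6 | 4-bromo-1,2-bis(benzyloxy)benzene | Brc1ccc(OCc2ccccc2)c(OCc2ccccc2)c1 | starting material
7 | (E)-2-(3,3-diethoxyprop-1-en-1-yl)-4,4,5,5-tetramethyl-1,3,2-dioxaborolane | CCOC(OCC)/C=C/B1OC(C)(C)C(C)(C)O1 | starting material
8 | (E)-1,2-bis(benzyloxy)-4-(3,3-diethoxyprop-1-en-1-yl)benzene | CCOC(OCC)/C=C/c1ccc(OCc2ccccc2)c(OCc2ccccc2)c1 | intermediate
9 | (2R,3S)-3-[3,4-bis(benzyloxy)phenyl]-2-(diethoxymethyl)oxirane | CCOC(OCC)[C@@H]1O[C@H]1c1ccc(OCc2ccccc2)c(OCc2ccccc2)c1 | intermediate
10 | 3,5-bis(benzyloxy)phenol | Oc1cc(OCc2ccccc2)cc(OCc2ccccc2)c1 | starting material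
11 | (2R,3R)-3-[3,4-bis(benzyloxy)phenyl]-3-[3,5-bis(benzyloxy)phenoxy]-1,1-diethoxypropan-2-ol | CCOC(OCC)[C@H](O)[C@H](Oc1cc(OCc2ccccc2)cc(OCc2ccccc2)c1)c1ccc(OCc2ccccc2)c(OCc2ccccc2)c1 | intermediate
12 | (2S,3R)-3-[3,4-bis(benzyloxy)phenyl]-3-[3,5-bis(benzyloxy)phenoxy]-1,1-diethoxypropan-2-yl 3,4,5-tris(benzyloxy)benzoate | CCOC(OCC)[C@@H](OC(=O)c1cc(OCc2ccccc2)c(OCc2ccccc2)c(OCc2ccccc2)c1)[C@H](Oc1cc(OCc2ccccc2)cc(OCc2ccccc2)c1)c1ccc(OCc2ccccc2)c(OCc2ccccc2)c1 | intermediate
13 | 5,7,3',4'-tetra-O-benzyl-4-ethoxyepicatechin 3-O-[3,4,5-tris(benzyloxy)benzoate] (2,3-cis; C4 not defined, both epimers converge) | CCOC1c2c(OCc3ccccc3)cc(OCc3ccccc3)cc2O[C@H](c2ccc(OCc3ccccc3)c(OCc3ccccc3)c2)[C@@H]1OC(=O)c1cc(OCc2ccccc2)c(OCc2ccccc2)c(OCc2ccccc2)c1 | intermediate (not isolated)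
14 | perbenzylated epicatechin 3-O-gallate-(4β→8)-epicatechin 3-O-gallate | O=C(O[C@@H]1[C@@H](c2c(OCc3ccccc3)cc(OCc3ccccc3)c3c2O[C@H](c2ccc(OCc4ccccc4)c(OCc4ccccc4)c2)[C@H](OC(=O)c2cc(OCc4ccccc4)c(OCc4ccccc4)c(OCc4ccccc4)c2)C3)c2c(OCc3ccccc3)cc(OCc3ccccc3)cc2O[C@@H]1c1ccc(OCc2ccccc2)c(OCc2ccccc2)c1)c1cc(OCc2ccccc2)c(OCc2ccccc2)c(OCc2ccccc2)c1 | intermediate
15 | octadeca-O-benzyl epicatechin-(4β→8)-epicatechin 3-O-gallate-(4β→8)-epicatechin 3-O-gallate | O=C(O[C@@H]1[C@@H](c2c(OCc3ccccc3)cc(OCc3ccccc3)c3c2O[C@H](c2ccc(OCc4ccccc4)c(OCc4ccccc4)c2)[C@H](OC(=O)c2cc(OCc4ccccc4)c(OCc4ccccc4)c(OCc4ccccc4)c2)C3)c2c(OCc3ccccc3)cc(OCc3ccccc3)c([C@H]3c4c(OCc5ccccc5)cc(OCc5ccccc5)cc4O[C@H](c4ccc(OCc5ccccc5)c(OCc5ccccc5)c4)[C@@H]3O)c2O[C@@H]1c1ccc(OCc2ccccc2)c(OCc2ccccc2)c1)c1cc(OCc2ccccc2)c(OCc2ccccc2)c(OCc2ccccc2)c1 | intermediate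
16 | epicatechin-(4β→8)-epicatechin 3-O-gallate-(4β→8)-epicatechin 3-O-gallate (CNP0279403.1) | O=C(O[C@@H]1[C@@H](c2c(O)cc(O)c3c2O[C@H](c2ccc(O)c(O)c2)[C@H](OC(=O)c2cc(O)c(O)c(O)c2)C3)c2c(O)cc(O)c([C@H]3c4c(O)cc(O)cc4O[C@H](c4ccc(O)c(O)c4)[C@@H]3O)c2O[C@@H]1c1ccc(O)c(O)c1)c1cc(O)c(O)c(O)c1 | target

**Step count and risks**

Total step count: 10. Longest linear sequence: 7 steps (steps 4 to 10, from compound 6).

Steps most likely to fail:

1. Step 8. The acyclic oxocarbenium ion may be captured intermolecularly (by 4 or by a second ring A) before the ring closes. The acetal next to the acyloxy-bearing carbon may ionize slowly. The cyclized cation may condense with itself, giving oligomers and eroding the C4 selectivity. Fallback: ring closure and interflavan bond formation are run as two separate operations, so that the nucleophile never meets the acyclic cation. Setting out from 12, cyclization alone under high dilution with catalytic BF3·OEt2 in CH2Cl2 containing ethanol (which returns the flavan C4 cation to its ether) should give the 4-ethoxyflavan gallate 13, now isolated. Compound 13 is then coupled with excess 4 under TMSOTf like any 4-alkoxyflavan electrophile, and the route is rejoined at 14. No new compound is made (F0).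

2. Step 7. Displacement at the hindered carbinol between the acetal and the aryloxy-bearing benzylic carbon may be slow. The neighbouring electron-rich aryl group may participate (retention or 1,2-aryl shift), or elimination may compete. Fallback: inversion by oxidation and reduction, then plain acylation. Setting out from 11, Dess–Martin periodinane (NaHCO3, CH2Cl2) should give (3R)-3-[3,4-bis(benzyloxy)phenyl]-3-[3,5-bis(benzyloxy)phenoxy]-1,1-diethoxypropan-2-one F1. LiBH(s-Bu)3 in THF at −78 °C should reduce it under Felkin–Anh (polar) control, hydride entering anti to the aryloxy group, to the syn alcohol (2S,3R)-3-[3,4-bis(benzyloxy)phenyl]-3-[3,5-bis(benzyloxy)phenoxy]-1,1-diethoxypropan-2-ol F2. Esterification with 3 (DCC, DMAP) comes back to the route at 12.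

3. Step 9. Electrophile 5 may condense with itself through its own free C8. The chain may grow further at C8 of the newly attached top unit. Attack may also occur at the C6 positions of 14. Fallback: a bromine-blocked electrophile. Setting out from 2, NBS (CH2Cl2, −78 °C to rt) should give 8-bromo-5,7,3',4'-tetra-O-benzyl-(−)-epicatechin F3. DDQ and 2-ethoxyethanol convert it into 8-bromo-5,7,3',4'-tetra-O-benzyl-4β-(2-ethoxyethoxy)-(−)-epicatechin F4. TMSOTf coupling with 14 gives the protected trimer brominated at C8 of the top unit F5, which can neither self-condense nor be extended. Hydrogenolysis (H2, Pd(OH)2/C, Et3N, THF/MeOH/H2O) removes the aryl bromide together with the benzyl groups and comes back to the route at 16.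

**Further compounds**

F0 | step 8 | none | none
F1 | step 7 | (3R)-3-[3,4-bis(benzyloxy)phenyl]-3-[3,5-bis(benzyloxy)phenoxy]-1,1-diethoxypropan-2-one | CCOC(OCC)C(=O)[C@H](Oc1cc(OCc2ccccc2)cc(OCc2ccccc2)c1)c1ccc(OCc2ccccc2)c(OCc2ccccc2)c1
F2 | step 7 | (2S,3R)-3-[3,4-bis(benzyloxy)phenyl]-3-[3,5-bis(benzyloxy)phenoxy]-1,1-diethoxypropan-2-ol | CCOC(OCC)[C@@H](O)[C@H](Oc1cc(OCc2ccccc2)cc(OCc2ccccc2)c1)c1ccc(OCc2ccccc2)c(OCc2ccccc2)c1
F3 | step 9 | 8-bromo-5,7,3',4'-tetra-O-benzyl-(−)-epicatechin | O[C@@H]1Cc2c(OCc3ccccc3)cc(OCc3ccccc3)c(Br)c2O[C@@H]1c1ccc(OCc2ccccc2)c(OCc2ccccc2)c1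
F4 | step 9 | 8-bromo-5,7,3',4'-tetra-O-benzyl-4β-(2-ethoxyethoxy)-(−)-epicatechin | CCOCCO[C@H]1c2c(OCc3ccccc3)cc(OCc3ccccc3)c(Br)c2O[C@H](c2ccc(OCc3ccccc3)c(OCc3ccccc3)c2)[C@@H]1O
F5 | step 9 | octadeca-O-benzyl 8-bromoepicatechin-(4β→8)-epicatechin 3-O-gallate-(4β→8)-epicatechin 3-O-gallate | O=C(O[C@@H]1[C@@H](c2c(OCc3ccccc3)cc(OCc3ccccc3)c3c2O[C@H](c2ccc(OCc4ccccc4)c(OCc4ccccc4)c2)[C@H](OC(=O)c2cc(OCc4ccccc4)c(OCc4ccccc4)c(OCc4ccccc4)c2)C3)c2c(OCc3ccccc3)cc(OCc3ccccc3)c([C@H]3c4c(OCc5ccccc5)cc(OCc5ccccc5)c(Br)c4O[C@H](c4ccc(OCc5ccccc5)c(OCc5ccccc5)c4)[C@@H]3O)c2O[C@@H]1c1ccc(OCc2ccccc2)c(OCc2ccccc2)c1)c1cc(OCc2ccccc2)c(OCc2ccccc2)c(OCc2ccccc2)c1
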